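**Retrosynthetic overview**
1. The quinone (ring B) is unveiled last: a C2'-phenol with a free para position (C5') is oxidised with (KSO3)2NO, and that phenol is carried through the route as a benzyl ether.
2. Feature: in ring C (O1, C2, C3, C4, C4a, C8a) the bonds O1–C8a and C4–C4a both end on the electron-rich ring A. O1, C8a, C4a and C4 are therefore the four atoms of an ortho-quinone methide, and C2–C3 is a two-carbon arylacetate enolate that carries ring B.
3. Key disconnection: C3–C4 and O1–C2 of the corresponding chroman-2-one, made by an isothiourea-catalysed formal [4+2] annulation that sets C3 (S), the only stereocentre.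
4. The lactone carbonyl is taken down to CH2 by hydride reduction to the phenol-alcohol and Mitsunobu re-closure of O1–C2.
5. Ring order: rings A and B are bought as benzaldehydes; ring C is closed in the key step as the lactone, opened and closed again as the ether; ring B is oxidised at the end.

Key step: step 7

Assumption: the sense of induction follows the accepted model for isothiourea-bound (Z)-enolates (bond formation anti to the pseudoaxial C2-phenyl group of the catalyst); on that model (2R,3S)-HyperBTM leads to the 3S lactone.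

**Route**

Step 1
Reactants: 1 2-hydroxy-4,5-dimethoxybenzaldehyde
Product: 2 2-(hydroxymethyl)-4,5-dimethoxyphenol
Conditions: NaBH4, MeOH/THF, 0 °C; aq. NH4Cl work-up, crude used directly
Reagents that add atoms: none
Why: Borohydride reduction of an aryl aldehyde to the benzylic alcohol, with no other reducible group present.

Step 2
Reactants: 2 2-(hydroxymethyl)-4,5-dimethoxyphenol; 3 sodium 4-methylbenzenesulfinate
Product: 4 4,5-dimethoxy-2-[(4-methylphenyl)sulfonylmethyl]phenol
Conditions: 3 (1.5 equiv), HCO2H/H2O, rt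
Reagents that add atoms: none
Why: Acid ionises the electron-rich salicyl alcohol to its benzylic cation/ortho-quinone methide, which the soft sulfinate should capture at sulfur (SN1-type sulfinate S-alkylation) to give the crystalline sulfone.

Step 3
Reactants: 5 2-hydroxy-3,4-dimethoxybenzaldehyde
Product: 6 2-(benzyloxy)-3,4-dimethoxybenzaldehyde
Conditions: BnBr, K2CO3, DMF, 60 °C
Reagents that add atoms: benzyl bromide, BrCc1ccccc1
Why: Williamson etherification of the phenoxide protects the future quinone oxygen as a group that is stable to base, hydride and mild acid.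

Step 4
Reactants: 6 2-(benzyloxy)-3,4-dimethoxybenzaldehyde
Product: 7 2-(benzyloxy)-3,4-dimethoxy-1-(2-methoxyethenyl)benzene (E/Z mixture)
Conditions: Ph3P(CH2OMe)Cl, KOtBu, THF, 0 °C to rt
Reagents that add atoms: (methoxymethyl)triphenylphosphonium chloride, COC[P+](c1ccccc1)(c1ccccc1)c1ccccc1.[Cl-]
Why: Wittig methoxymethylenation adds the one carbon that becomes C2; the alkene geometry is irrelevant because both isomers hydrolyse to the same aldehyde.

Step 5
Reactants: 7 2-(benzyloxy)-3,4-dimethoxy-1-(2-methoxyethenyl)benzene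
Product: 8 [2-(benzyloxy)-3,4-dimethoxyphenyl]acetaldehyde
Conditions: 2 M HCl, THF, 50 °C; crude used directly
Reagents that add atoms: water, O
Why: Acid hydrolysis of the enol ether (C-protonation, hemiacetal, loss of methanol) gives the arylacetaldehyde, and the benzyl ether tolerates dilute acid.

Step 6
Reactants: 8 [2-(benzyloxy)-3,4-dimethoxyphenyl]acetaldehyde
Product: 9 [2-(benzyloxy)-3,4-dimethoxyphenyl]acetic acid
Conditions: NaClO2, NaH2PO4, 2-methyl-2-butene, t-BuOH/H2O, 0 °C to rt
Reagents that add atoms: sodium chlorite, [Na+].[O-]Cl=O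
Why: Pinnick oxidation converts the aldehyde into the acid, and the alkene scavenger removes HOCl before it can chlorinate the electron-rich ring.

Step 7
Reactants: 4 4,5-dimethoxy-2-[(4-methylphenyl)sulfonylmethyl]phenol; 9 [2-(benzyloxy)-3,4-dimethoxyphenyl]acetic acid
Product: 12 (3S)-3-[2-(benzyloxy)-3,4-dimethoxyphenyl]-6,7-dimethoxychroman-2-one, via mixed pivalic anhydride 10 (not isolated), via ortho-quinone methide 11 (not isolated)
Conditions: 9 (1.5 equiv), t-BuCOCl (1.5 equiv), iPr2NEt (1.5 equiv), CH2Cl2, 0 °C, 20 min; then (2R,3S)-3-isopropyl-2-phenyl-3,4-dihydro-2H-benzo[4,5]thiazolo[3,2-a]pyrimidine ((2R,3S)-HyperBTM, 10 mol%), 4 (1.0 equiv), iPr2NEt (2.5 equiv), 0 °C to rt; cold 1 M HCl wash, crude 12 used at once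
Reagents that add atoms: pivaloyl chloride, CC(C)(C)C(Cl)=O (its atoms enter intermediate 10 only and leave as pivalic acid)
Why: iPr2NEt deprotonates phenol 4 and sulfinate is expelled to give methide 11 (its formation eased by the methoxy group para to the benzylic carbon), while the isothiourea is acylated by anhydride 10 and deprotonated to a (Z)-ammonium enolate locked coplanar with the catalyst by an O···S contact. Michael addition of the enolate carbon to the exocyclic CH2 of 11 forms C3–C4 and rearomatises ring A to a phenoxide. The phenoxide closes ring C by acyl substitution on the acyl ammonium (6-exo-trig lactonisation, O1–C2) and releases the catalyst. The closest known reaction type is the isothiourea- or carbene-catalysed Michael addition-lactonisation of arylacetic-acid-derived enolates with ortho-quinone methides to 3,4-dihydrocoumarins. C3, the only new stereocentre, is set by the catalyst: the pseudoaxial C2-phenyl group of (2R,3S)-HyperBTM shields the Re face of the enolate, so the methide adds to the Si face and gives 3S. The step needs C-alkylation to win over O-acylation of the phenol and over self-condensation of the methide, and the product must not enolise; slow release of 11 into an excess of enolate, the hindered amine base and immediate reduction of crude 12 are meant to secure this.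

Step 8
Reactants: 12 (3S)-3-[2-(benzyloxy)-3,4-dimethoxyphenyl]-6,7-dimethoxychroman-2-one
Product: 13 2-[(2S)-2-[2-(benzyloxy)-3,4-dimethoxyphenyl]-3-hydroxypropyl]-4,5-dimethoxyphenol
Conditions: LiAlH4, THF, −20 to 0 °C; aqueous work-up
Reagents that add atoms: none
Why: Hydride reduction of the aryl ester (lactone) gives the primary alcohol and the ring A phenol; at low temperature hydride delivery should outrun enolisation, so C3 stays S.

Step 9
Reactants: 13 2-[(2S)-2-[2-(benzyloxy)-3,4-dimethoxyphenyl]-3-hydroxypropyl]-4,5-dimethoxyphenol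
Product: 14 (3S)-3-[2-(benzyloxy)-3,4-dimethoxyphenyl]-6,7-dimethoxychroman
Conditions: PPh3, DIAD, THF, 0 °C to rt
Reagents that add atoms: none
Why: Intramolecular Mitsunobu etherification (6-exo-tet SN2 of the phenol on the activated primary carbon) re-forms O1–C2; the stereocentre is not the reacting carbon and is untouched.

Step 10
Reactants: 14 (3S)-3-[2-(benzyloxy)-3,4-dimethoxyphenyl]-6,7-dimethoxychroman
Product: 15 6-[(3S)-6,7-dimethoxy-3,4-dihydro-2H-chromen-3-yl]-2,3-dimethoxyphenol
Conditions: H2 (1 atm), 10% Pd/C, EtOAc/EtOH, rt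
Reagents that add atoms: none
Why: Hydrogenolysis of the benzyl aryl ether frees the C2'-phenol; the chroman ether, the methyl ethers and the C3–H centre are inert under these conditions.

Step 11
Reactants: 15 6-[(3S)-6,7-dimethoxy-3,4-dihydro-2H-chromen-3-yl]-2,3-dimethoxyphenol
Product: 16 5-[(3S)-6,7-dimethoxy-3,4-dihydro-2H-chromen-3-yl]-2,3-dimethoxycyclohexa-2,5-diene-1,4-dione
Conditions: (KSO3)2NO (2.5 equiv), KH2PO4, H2O/acetone, rt; neutral work-up
Reagents that add atoms: potassium nitrosodisulfonate, [K+].[K+].[O]N(S([O-])(=O)=O)S([O-])(=O)=O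
Why: Teuber oxidation of a phenol with a free para position (C5') gives the para-quinone; ring A carries no free phenol and should be spared, and the buffered medium avoids base-induced racemisation at C3.

**Compound list**
1 | 2-hydroxy-4,5-dimethoxybenzaldehyde | COc1cc(O)c(C=O)cc1OC | starting material
2 | 2-(hydroxymethyl)-4,5-dimethoxyphenol | COc1cc(O)c(CO)cc1OC | intermediate
3 | sodium 4-methylbenzenesulfinate | Cc1ccc(cc1)S(=O)[O-].[Na+] | starting material
4 | 4,5-dimethoxy-2-[(4-methylphenyl)sulfonylmethyl]phenol | Cc1ccc(cc1)S(=O)(=O)Cc1cc(OC)c(OC)cc1O | intermediate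
5 | 2-hydroxy-3,4-dimethoxybenzaldehyde | COc1ccc(C=O)c(O)c1OC | starting material
6 | 2-(benzyloxy)-3,4-dimethoxybenzaldehyde | COc1ccc(C=O)c(OCc2ccccc2)c1OC | intermediate
7 | 2-(benzyloxy)-3,4-dimethoxy-1-(2-methoxyethenyl)benzene (E/Z mixture) | COC=Cc1ccc(OC)c(OC)c1OCc1ccccc1 | intermediate
8 | [2-(benzyloxy)-3,4-dimethoxyphenyl]acetaldehyde | O=CCc1ccc(OC)c(OC)c1OCc1ccccc1 | intermediate
9 | [2-(benzyloxy)-3,4-dimethoxyphenyl]acetic acid | OC(=O)Cc1ccc(OC)c(OC)c1OCc1ccccc1 | intermediate
10 | [2-(benzyloxy)-3,4-dimethoxyphenyl]acetic 2,2-dimethylpropanoic anhydride | CC(C)(C)C(=O)OC(=O)Cc1ccc(OC)c(OC)c1OCc1ccccc1 | intermediate (not isolated)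
11 | 3,4-dimethoxy-6-methylidenecyclohexa-2,4-dien-1-one | C=C1C=C(OC)C(OC)=CC1=O | intermediate (not isolated)
12 | (3S)-3-[2-(benzyloxy)-3,4-dimethoxyphenyl]-6,7-dimethoxychroman-2-one | O=C1Oc2cc(OC)c(OC)cc2C[C@H]1c1ccc(OC)c(OC)c1OCc1ccccc1 | intermediate
13 | 2-[(2S)-2-[2-(benzyloxy)-3,4-dimethoxyphenyl]-3-hydroxypropyl]-4,5-dimethoxyphenol | OC[C@@H](Cc1cc(OC)c(OC)cc1O)c1ccc(OC)c(OC)c1OCc1ccccc1 | intermediate
14 | (3S)-3-[2-(benzyloxy)-3,4-dimethoxyphenyl]-6,7-dimethoxychroman | COc1ccc([C@H]2COc3cc(OC)c(OC)cc3C2)c(OCc2ccccc2)c1OC | intermediate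
15 | 6-[(3S)-6,7-dimethoxy-3,4-dihydro-2H-chromen-3-yl]-2,3-dimethoxyphenol | COc1ccc([C@H]2COc3cc(OC)c(OC)cc3C2)c(O)c1OC | intermediate
16 | 5-[(3S)-6,7-dimethoxy-3,4-dihydro-2H-chromen-3-yl]-2,3-dimethoxycyclohexa-2,5-diene-1,4-dione | COC1=C(OC)C(=O)C([C@H]2COc3cc(OC)c(OC)cc3C2)=CC1=O | target

**Step count and risks**
Total steps: 11. Longest linear sequence: 9 (steps 3 to 11, from aldehyde 5).

Steps most likely to fail:

Step 7. The phenol oxygen of 4 may be acylated by the anhydride or the acyl ammonium before sulfinate is lost. The unsubstituted methide may condense with itself. Enolisation of the acyl ammonium or of the aryl-ester product may erode the enantiomeric purity. The fallback sets the centre with an auxiliary; it sets out from acid 9 (with aldehyde 1 for ring A) and comes back at 13, replacing steps 7 and 8. Acid 9 would be activated with t-BuCOCl/Et3N and coupled with (4S)-4-benzyl-1,3-oxazolidin-2-one and LiCl to give (4S)-4-benzyl-3-{[2-(benzyloxy)-3,4-dimethoxyphenyl]acetyl}-1,3-oxazolidin-2-one F1. Aldehyde 1 would be protected with chloromethyl methyl ether/iPr2NEt as 4,5-dimethoxy-2-(methoxymethoxy)benzaldehyde F2, reduced with NaBH4 to [4,5-dimethoxy-2-(methoxymethoxy)phenyl]methanol F3 and converted with CBr4/PPh3 into 1-(bromomethyl)-4,5-dimethoxy-2-(methoxymethoxy)benzene F4, used at once. Evans alkylation of the sodium (Z)-enolate of F1 (NaN(SiMe3)2, THF, −78 °C) with F4, on the face away from the benzyl group of the auxiliary, should give (4S)-4-benzyl-3-{(2S)-2-[2-(benzyloxy)-3,4-dimethoxyphenyl]-3-[4,5-dimethoxy-2-(methoxymethoxy)phenyl]propanoyl}-1,3-oxazolidin-2-one F5. LiBH4 (THF, a little MeOH, 0 °C) would cleave the auxiliary reductively to (2S)-2-[2-(benzyloxy)-3,4-dimethoxyphenyl]-3-[4,5-dimethoxy-2-(methoxymethoxy)phenyl]propan-1-ol F6. HCl in MeOH would then remove the methoxymethyl group to give phenol-alcohol 13.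

Step 8. The α-aryl aryl ester, or the aldehyde that forms fleetingly after the first hydride transfer, may enolise under the basic hydride and lose enantiopurity. The fallback sets out from 12 and comes back at 13. Methanol and a catalytic amount of 4-(dimethylamino)pyridine are added to the annulation mixture, or to crude 12, to open the lactone to the much less acidic alkyl ester methyl (2S)-2-[2-(benzyloxy)-3,4-dimethoxyphenyl]-3-(2-hydroxy-4,5-dimethoxyphenyl)propanoate F7. This ester is reduced promptly with LiBH4 in THF to 13.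

Step 2. Under acid the electron-rich salicyl alcohol 2 may undergo Friedel-Crafts self-condensation to diarylmethane oligomers faster than sulfinate capture. The fallback avoids 2; it sets out from aldehyde 1 and comes back at 4, replacing steps 1 and 2. Reductive amination of 1 with Me2NH and NaBH(OAc)3 would give the Mannich base 2-[(dimethylamino)methyl]-4,5-dimethoxyphenol F8. Heating F8 with sulfinate 3 and AcOH in DMF at 100 °C should exchange the amine for the sulfonyl group by elimination-addition and give 4.

**Further compounds**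
F1 | step 7 | (4S)-4-benzyl-3-{[2-(benzyloxy)-3,4-dimethoxyphenyl]acetyl}-1,3-oxazolidin-2-one | O=C1OC[C@H](Cc2ccccc2)N1C(=O)Cc1ccc(OC)c(OC)c1OCc1ccccc1
F2 | step 7 | 4,5-dimethoxy-2-(methoxymethoxy)benzaldehyde | COCOc1cc(OC)c(OC)cc1C=O
F3 | step 7 | [4,5-dimethoxy-2-(methoxymethoxy)phenyl]methanol | COCOc1cc(OC)c(OC)cc1CO
F4 | step 7 | 1-(bromomethyl)-4,5-dimethoxy-2-(methoxymethoxy)benzene | COCOc1cc(OC)c(OC)cc1CBr
F5 | step 7 | (4S)-4-benzyl-3-{(2S)-2-[2-(benzyloxy)-3,4-dimethoxyphenyl]-3-[4,5-dimethoxy-2-(methoxymethoxy)phenyl]propanoyl}-1,3-oxazolidin-2-one | O=C1OC[C@H](Cc2ccccc2)N1C(=O)[C@@H](Cc1cc(OC)c(OC)cc1OCOC)c1ccc(OC)c(OC)c1OCc1ccccc1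
F6 | step 7 | (2S)-2-[2-(benzyloxy)-3,4-dimethoxyphenyl]-3-[4,5-dimethoxy-2-(methoxymethoxy)phenyl]propan-1-ol | OC[C@@H](Cc1cc(OC)c(OC)cc1OCOC)c1ccc(OC)c(OC)c1OCc1ccccc1
F7 | step 8 | methyl (2S)-2-[2-(benzyloxy)-3,4-dimethoxyphenyl]-3-(2-hydroxy-4,5-dimethoxyphenyl)propanoate | COC(=O)[C@@H](Cc1cc(OC)c(OC)cc1O)c1ccc(OC)c(OC)c1OCc1ccccc1
F8 | step 2 | 2-[(dimethylamino)methyl]-4,5-dimethoxyphenol | CN(C)Cc1cc(OC)c(OC)cc1O
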